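**Retrosynthetic overview**

1. The target is a (2S)-flavanone (rings A, B, C) with a 2-prenyl-3-methyl-4-hydroxybutyl chain on C8. The endgame is global MOM removal, allyl-to-prenyl cross-metathesis, and closure of ring C (O1–C2) by catalyst-controlled oxa-Michael addition of the C8a phenol of a 2′-hydroxychalcone.
2. The strategy rests on ring A: O1 sits on C8a and the C4 carbonyl carbon on the adjacent C4a, and this ortho pair is flanked by the C5 oxygen and the C8 chain. That is the pattern a 3-alkoxy-6-alkylbenzyne leaves, so O–C8a and C4–C4a are made together by inserting that aryne into the acyl–oxygen bond of a ring B cinnamic acid.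
3. The aryne comes from a 2-(trimethylsilyl)aryl triflate built on phloroglucinol: bis-MOM ether, acetate-controlled bromination and iodination at the two positions flanking the third oxygen, Negishi coupling at C–I, retro-Brook silylation at C–Br, triflation.
4. Both side-chain stereocentres come from (S)-β-methyl-γ-butyrolactone by trans-selective allylation. An allyl group stands in for prenyl until after the aryne step, because a prenyl terminus tethered at C8 would be placed for an intramolecular aryne–ene reaction.
5. Ring order: rings A and B are bought and joined in the key step without ring formation; ring C is the only ring closed, afterwards.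

Key step: step 15

Assumption: (S)-4-methyldihydrofuran-2(3H)-one is taken as a purchasable chiral building block, and the quinidine-derived thiourea is taken as the pseudoenantiomer that gives 2S in step 16 (the quinine-derived one would be used if the facial sense proves to be the reverse).

**Route**

Step 1
Reactants: 1 (S)-4-methyldihydrofuran-2(3H)-one; 2 allyl bromide
Product: 4 (3S,4S)-4-methyl-3-(prop-2-en-1-yl)dihydrofuran-2(3H)-one, via lithium enolate 3 (not isolated)
Conditions: LiN(i-Pr)2, THF, −78 °C; then 2, −78 → −40 °C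
Reagents that add atoms: none
Why: Enolate alkylation of a β-substituted γ-butyrolactone takes place on the face opposite the C4 methyl group, so the new C3 centre should be set trans (3S) under substrate control.

Step 2
Reactants: 4 (3S,4S)-4-methyl-3-(prop-2-en-1-yl)dihydrofuran-2(3H)-one
Product: 5 (2S,3S)-4-hydroxy-N-methoxy-N,3-dimethyl-2-(prop-2-en-1-yl)butanamide
Conditions: MeNH(OMe)·HCl, AlMe3, CH2Cl2, 0 °C → rt
Reagents that add atoms: N,O-dimethylhydroxylamine hydrochloride, CNOC.Cl
Why: Weinreb aminolysis with the aluminium amide opens the lactone at the acyl carbon without touching either stereocentre and frees the primary alcohol that becomes the CH2OH of the target.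

Step 3
Reactants: 5 (2S,3S)-4-hydroxy-N-methoxy-N,3-dimethyl-2-(prop-2-en-1-yl)butanamide
Product: 6 (2S,3S)-N-methoxy-4-(methoxymethoxy)-N,3-dimethyl-2-(prop-2-en-1-yl)butanamide
Conditions: MOMCl, i-Pr2NEt, CH2Cl2, 0 °C → rt
Reagents that add atoms: chloromethyl methyl ether, COCCl
Why: Base-mediated O-alkylation caps the primary alcohol before it can relactonise, as an acetal that withstands organometallic reagents and hot fluoride.

Step 4
Reactants: 6 (2S,3S)-N-methoxy-4-(methoxymethoxy)-N,3-dimethyl-2-(prop-2-en-1-yl)butanamide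
Product: 8 (2S,3S)-4-(methoxymethoxy)-3-methyl-2-(prop-2-en-1-yl)butan-1-ol, via aldehyde 7 (not isolated)
Conditions: i-Bu2AlH, THF, −78 °C; then MeOH, NaBH4, −78 → 0 °C
Reagents that add atoms: none
Why: Hydride reduction of a Weinreb amide stops at the chelated hemiaminal, and the aldehyde released on methanol quench is reduced at once by NaBH4, which should avoid epimerisation of the α-centre.

Step 5
Reactants: 8 (2S,3S)-4-(methoxymethoxy)-3-methyl-2-(prop-2-en-1-yl)butan-1-ol
Product: 9 (4S,5S)-4-(iodomethyl)-6-(methoxymethoxy)-5-methylhex-1-ene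
Conditions: PPh3, I2, imidazole, CH2Cl2, 0 °C → rt
Reagents that add atoms: iodine, II
Why: Appel-type iodination displaces the alkoxyphosphonium by SN2 at a primary carbon that carries no stereocentre, under buffered conditions that spare the MOM ether and the alkene.

Step 6
Reactants: 10 phloroglucinol
Product: 11 3,5-bis(methoxymethoxy)phenol
Conditions: MOMCl (2 equiv), i-Pr2NEt, DMF, 0 °C → rt
Reagents that add atoms: chloromethyl methyl ether, COCCl
Why: Statistical O-alkylation with two equivalents of MOMCl should give the bis-ether, separable from mono- and tris-ether by chromatography, leaving free the one oxygen that later becomes the triflate.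

Step 7
Reactants: 11 3,5-bis(methoxymethoxy)phenol
Product: 12 3,5-bis(methoxymethoxy)phenyl acetate
Conditions: Ac2O, pyridine, CH2Cl2, rt
Reagents that add atoms: acetic anhydride, CC(=O)OC(C)=O
Why: Acetylation turns the free phenol into a weakly donating ester, so that the two MOM ethers alone direct the halogenations that follow.

Step 8
Reactants: 12 3,5-bis(methoxymethoxy)phenyl acetate
Product: 13 2-bromo-3,5-bis(methoxymethoxy)phenyl acetate
Conditions: NBS (1 equiv), MeCN, −20 → 0 °C
Reagents that add atoms: N-bromosuccinimide, O=C1CCC(=O)N1Br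
Why: Electrophilic aromatic bromination should go to the position ortho to one MOM ether and para to the other (next to the acetate), not to the more hindered position between them, as with resorcinol diethers.

Step 9
Reactants: 13 2-bromo-3,5-bis(methoxymethoxy)phenyl acetate
Product: 14 2-bromo-6-iodo-3,5-bis(methoxymethoxy)phenyl acetate
Conditions: NIS, CF3CO2H (cat.), MeCN, 0 °C → rt
Reagents that add atoms: N-iodosuccinimide, O=C1CCC(=O)N1I
Why: A second electrophilic halogenation takes the remaining ortho/para-activated position beside the acetate, giving two different halogens that can be addressed one after the other.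

Step 10
Reactants: 9 (4S,5S)-4-(iodomethyl)-6-(methoxymethoxy)-5-methylhex-1-ene; 14 2-bromo-6-iodo-3,5-bis(methoxymethoxy)phenyl acetate
Product: 16 2-bromo-3,5-bis(methoxymethoxy)-6-[(2R,3S)-4-(methoxymethoxy)-3-methyl-2-(prop-2-en-1-yl)butyl]phenyl acetate, via alkylzinc iodide 15 (not isolated)
Conditions: Zn dust, LiCl, THF, 40 °C; then 14, Pd2(dba)3 (2.5 mol %), SPhos (10 mol %), THF, rt
Reagents that add atoms: none
Why: Zinc inserts into the primary C–I bond and the alkylzinc undergoes Negishi coupling at the aryl iodide, which adds to zerovalent palladium much faster than the aryl bromide, with no stereocentre involved.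

Step 11
Reactants: 16 2-bromo-3,5-bis(methoxymethoxy)-6-[(2R,3S)-4-(methoxymethoxy)-3-methyl-2-(prop-2-en-1-yl)butyl]phenyl acetate
Product: 17 2-bromo-3,5-bis(methoxymethoxy)-6-[(2R,3S)-4-(methoxymethoxy)-3-methyl-2-(prop-2-en-1-yl)butyl]phenol
Conditions: K2CO3, MeOH, 0 °C → rt
Reagents that add atoms: none
Why: Base-catalysed transesterification removes the aryl acetate while the MOM ethers, the aryl bromide and the alkene are inert.

Step 12
Reactants: 17 2-bromo-3,5-bis(methoxymethoxy)-6-[(2R,3S)-4-(methoxymethoxy)-3-methyl-2-(prop-2-en-1-yl)butyl]phenol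
Product: 20 3,5-bis(methoxymethoxy)-2-[(2R,3S)-4-(methoxymethoxy)-3-methyl-2-(prop-2-en-1-yl)butyl]-6-(trimethylsilyl)phenyl trifluoromethanesulfonate, via aryl trimethylsilyl ether 18 (not isolated), via lithium 2-silylphenoxide 19 (not isolated)
Conditions: (Me3Si)2NH, THF, 65 °C, evaporate; n-BuLi, THF, −78 °C; Tf2O, −78 °C
Reagents that add atoms: hexamethyldisilazane, C[Si](C)(C)N[Si](C)(C)C; trifluoromethanesulfonic anhydride, O=S(=O)(OS(=O)(=O)C(F)(F)F)C(F)(F)F
Why: O-silylation, bromine–lithium exchange and 1,3 O→C silyl migration (retro-Brook rearrangement) place silicon exactly where the bromine was, and the resulting phenoxide is triflated to give the ortho-silylaryl triflate.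

Step 13
Reactants: 21 2,4-dihydroxybenzaldehyde
Product: 22 2,4-bis(methoxymethoxy)benzaldehyde
Conditions: MOMCl, i-Pr2NEt, CH2Cl2, 40 °C
Reagents that add atoms: chloromethyl methyl ether, COCCl
Why: O-alkylation protects both ring B phenols, the hydrogen-bonded ortho hydroxyl reacting on warming with excess reagent.

Step 14
Reactants: 22 2,4-bis(methoxymethoxy)benzaldehyde; 23 malonic acid
Product: 25 (E)-3-[2,4-bis(methoxymethoxy)phenyl]prop-2-enoic acid, via benzylidenemalonic acid 24 (not isolated)
Conditions: pyridine, piperidine (cat.), 90 °C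
Reagents that add atoms: none
Why: Knoevenagel–Doebner condensation with decarboxylation gives the E-cinnamic acid in a basic medium that leaves the MOM ethers untouched.

Step 15
Reactants: 20 3,5-bis(methoxymethoxy)-2-[(2R,3S)-4-(methoxymethoxy)-3-methyl-2-(prop-2-en-1-yl)butyl]-6-(trimethylsilyl)phenyl trifluoromethanesulfonate; 25 (E)-3-[2,4-bis(methoxymethoxy)phenyl]prop-2-enoic acid
Product: 27 (E)-1-{2-hydroxy-4,6-bis(methoxymethoxy)-3-[(2R,3S)-4-(methoxymethoxy)-3-methyl-2-(prop-2-en-1-yl)butyl]phenyl}-3-[2,4-bis(methoxymethoxy)phenyl]prop-2-en-1-one, via aryne 26 (not isolated)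
Conditions: CsF (4 equiv), 25 (2 equiv), THF, 125 °C, sealed tube
Reagents that add atoms: none
Why: Fluoride attacks silicon and triflate leaves from the neighbouring carbon to give aryne 26; the cinnamate oxygen adds to C8a, the aryl anion formed at C4a attacks the adjacent ester carbonyl through a four-membered alkoxide, and its collapse moves the cinnamoyl group onto C4a and leaves the C8a phenoxide, forming O–C8a and C4–C4a. The closest known reaction type is the CsF-mediated insertion of arynes into the C–O bond of carboxylic acids, which gives ortho-hydroxyaryl ketones. No ring is closed and no stereocentre is formed, and the E-alkene of the acid is carried over unchanged. The step needs regioselective addition at C8a: the inductively withdrawing C5 OMOM group polarises the aryne so that negative charge develops at C4a beside it, which should outweigh the modest steric shielding of C8a by the C8 CH2 group. It also needs the aryne to be intercepted intermolecularly, which is why the chain carries a terminal allyl group (no allylic hydrogen is placed for an intramolecular aryne–ene reaction, as it would be with a prenyl group held near C8a) and why the acid is used in excess. Acyl transfer should be favoured over protonation of the aryl anion by the high temperature and aprotic medium, and any material that has already cyclised can be returned to 27 by brief KOH/EtOH treatment before purification.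

Step 16
Reactants: 27 (E)-1-{2-hydroxy-4,6-bis(methoxymethoxy)-3-[(2R,3S)-4-(methoxymethoxy)-3-methyl-2-(prop-2-en-1-yl)butyl]phenyl}-3-[2,4-bis(methoxymethoxy)phenyl]prop-2-en-1-one
Product: 28 (2S)-2-[2,4-bis(methoxymethoxy)phenyl]-5,7-bis(methoxymethoxy)-8-[(2R,3S)-4-(methoxymethoxy)-3-methyl-2-(prop-2-en-1-yl)butyl]chroman-4-one
Conditions: 9-amino-9-deoxy-epi-quinidine N′-[3,5-bis(trifluoromethyl)phenyl]thiourea (10 mol %), toluene, rt
Reagents that add atoms: none
Why: In this bifunctional cinchona-thiourea catalysed intramolecular oxa-Michael addition (6-endo-trig) the quinuclidine nitrogen activates the C8a phenol and the thiourea binds the enone, so the catalyst chooses the enone face and should set C2 as S, the remote side-chain centres having little influence.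

Step 17
Reactants: 28 (2S)-2-[2,4-bis(methoxymethoxy)phenyl]-5,7-bis(methoxymethoxy)-8-[(2R,3S)-4-(methoxymethoxy)-3-methyl-2-(prop-2-en-1-yl)butyl]chroman-4-one
Product: 29 (2S)-2-[2,4-bis(methoxymethoxy)phenyl]-5,7-bis(methoxymethoxy)-8-[(2R,3S)-4-(methoxymethoxy)-3-methyl-2-(3-methylbut-2-en-1-yl)butyl]chroman-4-one
Conditions: second-generation Grubbs catalyst RuCl2(=CHPh)(PCy3)(H2IMes) (5 mol %), 2-methylbut-2-ene, CH2Cl2, 40 °C
Reagents that add atoms: 2-methylbut-2-ene, CC=C(C)C
Why: Olefin cross-metathesis of the terminal alkene with excess 2-methylbut-2-ene installs the prenyl terminus (no E/Z issue) with loss of propene, under neutral conditions that leave the flavanone and its C2 centre alone.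

Step 18
Reactants: 29 (2S)-2-[2,4-bis(methoxymethoxy)phenyl]-5,7-bis(methoxymethoxy)-8-[(2R,3S)-4-(methoxymethoxy)-3-methyl-2-(3-methylbut-2-en-1-yl)butyl]chroman-4-one
Product: 30 (2S)-2-(2,4-dihydroxyphenyl)-5,7-dihydroxy-8-[(2R,3S)-4-hydroxy-3-methyl-2-(3-methylbut-2-en-1-yl)butyl]chroman-4-one (CNP0262638.1)
Conditions: HCl (3 M aq), MeOH, 45 °C
Reagents that add atoms: none
Why: Acid-catalysed acetal exchange with methanol removes all five MOM groups as dimethoxymethane, under conditions kept mild so as to spare the prenyl alkene and the C2 stereocentre.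

**Compound list**

1 | (S)-4-methyldihydrofuran-2(3H)-one ((S)-β-methyl-γ-butyrolactone) | C[C@@H]1COC(=O)C1 | starting material
2 | allyl bromide | C=CCBr | starting material
3 | lithium enolate of 1 | C[C@@H]1COC([O-])=C1.[Li+] | intermediate
4 | (3S,4S)-4-methyl-3-(prop-2-en-1-yl)dihydrofuran-2(3H)-one | C=CC[C@@H]1C(=O)OC[C@H]1C | intermediate
5 | (2S,3S)-4-hydroxy-N-methoxy-N,3-dimethyl-2-(prop-2-en-1-yl)butanamide | C=CC[C@H](C(=O)N(C)OC)[C@H](C)CO | intermediate
6 | (2S,3S)-N-methoxy-4-(methoxymethoxy)-N,3-dimethyl-2-(prop-2-en-1-yl)butanamide | C=CC[C@H](C(=O)N(C)OC)[C@H](C)COCOC | intermediate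
7 | (2S,3S)-4-(methoxymethoxy)-3-methyl-2-(prop-2-en-1-yl)butanal | C=CC[C@H](C=O)[C@H](C)COCOC | intermediate
8 | (2S,3S)-4-(methoxymethoxy)-3-methyl-2-(prop-2-en-1-yl)butan-1-ol | C=CC[C@H](CO)[C@H](C)COCOC | intermediate
9 | (4S,5S)-4-(iodomethyl)-6-(methoxymethoxy)-5-methylhex-1-ene | C=CC[C@H](CI)[C@H](C)COCOC | intermediate
10 | phloroglucinol | Oc1cc(O)cc(O)c1 | starting material
11 | 3,5-bis(methoxymethoxy)phenol | COCOc1cc(O)cc(OCOC)c1 | intermediate
12 | 3,5-bis(methoxymethoxy)phenyl acetate | CC(=O)Oc1cc(OCOC)cc(OCOC)c1 | intermediate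
13 | 2-bromo-3,5-bis(methoxymethoxy)phenyl acetate | CC(=O)Oc1cc(OCOC)cc(OCOC)c1Br | intermediate
14 | 2-bromo-6-iodo-3,5-bis(methoxymethoxy)phenyl acetate | CC(=O)Oc1c(I)c(OCOC)cc(OCOC)c1Br | intermediate
15 | [(2S,3S)-4-(methoxymethoxy)-3-methyl-2-(prop-2-en-1-yl)butyl]zinc iodide | C=CC[C@H](C[Zn]I)[C@H](C)COCOC | intermediate
16 | 2-bromo-3,5-bis(methoxymethoxy)-6-[(2R,3S)-4-(methoxymethoxy)-3-methyl-2-(prop-2-en-1-yl)butyl]phenyl acetate | C=CC[C@H](Cc1c(OCOC)cc(OCOC)c(Br)c1OC(C)=O)[C@H](C)COCOC | intermediate
17 | 2-bromo-3,5-bis(methoxymethoxy)-6-[(2R,3S)-4-(methoxymethoxy)-3-methyl-2-(prop-2-en-1-yl)butyl]phenol | C=CC[C@H](Cc1c(OCOC)cc(OCOC)c(Br)c1O)[C@H](C)COCOC | intermediate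
18 | trimethylsilyl ether of 17 | C=CC[C@H](Cc1c(OCOC)cc(OCOC)c(Br)c1O[Si](C)(C)C)[C@H](C)COCOC | intermediate
19 | lithium 3,5-bis(methoxymethoxy)-2-[(2R,3S)-4-(methoxymethoxy)-3-methyl-2-(prop-2-en-1-yl)butyl]-6-(trimethylsilyl)phenoxide | C=CC[C@H](Cc1c(OCOC)cc(OCOC)c([Si](C)(C)C)c1[O-])[C@H](C)COCOC.[Li+] | intermediate
20 | 3,5-bis(methoxymethoxy)-2-[(2R,3S)-4-(methoxymethoxy)-3-methyl-2-(prop-2-en-1-yl)butyl]-6-(trimethylsilyl)phenyl trifluoromethanesulfonate | C=CC[C@H](Cc1c(OCOC)cc(OCOC)c([Si](C)(C)C)c1OS(=O)(=O)C(F)(F)F)[C@H](C)COCOC | intermediate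
21 | 2,4-dihydroxybenzaldehyde | O=Cc1ccc(O)cc1O | starting material
22 | 2,4-bis(methoxymethoxy)benzaldehyde | COCOc1ccc(C=O)c(OCOC)c1 | intermediate
23 | malonic acid | OC(=O)CC(=O)O | starting material
24 | 2-[2,4-bis(methoxymethoxy)benzylidene]malonic acid | OC(=O)C(=Cc1ccc(OCOC)cc1OCOC)C(=O)O | intermediate
25 | (E)-3-[2,4-bis(methoxymethoxy)phenyl]prop-2-enoic acid | OC(=O)/C=C/c1ccc(OCOC)cc1OCOC | intermediate
26 | 3,5-bis(methoxymethoxy)-6-[(2R,3S)-4-(methoxymethoxy)-3-methyl-2-(prop-2-en-1-yl)butyl]benzyne (aryne bond C4a≡C8a) | C=CC[C@H](CC1=C(OCOC)C=C(OCOC)C#C1)[C@H](C)COCOC | intermediate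
27 | (E)-1-{2-hydroxy-4,6-bis(methoxymethoxy)-3-[(2R,3S)-4-(methoxymethoxy)-3-methyl-2-(prop-2-en-1-yl)butyl]phenyl}-3-[2,4-bis(methoxymethoxy)phenyl]prop-2-en-1-one | C=CC[C@H](Cc1c(OCOC)cc(OCOC)c(C(=O)/C=C/c2ccc(OCOC)cc2OCOC)c1O)[C@H](C)COCOC | intermediate
28 | (2S)-2-[2,4-bis(methoxymethoxy)phenyl]-5,7-bis(methoxymethoxy)-8-[(2R,3S)-4-(methoxymethoxy)-3-methyl-2-(prop-2-en-1-yl)butyl]chroman-4-one | C=CC[C@H](Cc1c(OCOC)cc(OCOC)c2c1O[C@H](c1ccc(OCOC)cc1OCOC)CC2=O)[C@H](C)COCOC | intermediate
29 | (2S)-2-[2,4-bis(methoxymethoxy)phenyl]-5,7-bis(methoxymethoxy)-8-[(2R,3S)-4-(methoxymethoxy)-3-methyl-2-(3-methylbut-2-en-1-yl)butyl]chroman-4-one | CC(C)=CC[C@H](Cc1c(OCOC)cc(OCOC)c2c1O[C@H](c1ccc(OCOC)cc1OCOC)CC2=O)[C@H](C)COCOC | intermediate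
30 | (2S)-2-(2,4-dihydroxyphenyl)-5,7-dihydroxy-8-[(2R,3S)-4-hydroxy-3-methyl-2-(3-methylbut-2-en-1-yl)butyl]chroman-4-one | CC(C)=CC[C@H](Cc1c(O)cc(O)c2c1O[C@H](c1ccc(O)cc1O)CC2=O)[C@H](C)CO | target

**Step count and risks**

Total steps: 18. Longest linear sequence: 12 steps (steps 1–5, 10–12, 15–18).

Steps most likely to fail:

1. Step 15 (aryne insertion). The aryne may be consumed by other paths: carboxylate addition at C4a instead of C8a, protonation of the aryl anion before acyl transfer (leaving the O-aryl cinnamate), arylation of the product phenoxide by a second aryne, or unselective closure of ring C in the hot basic medium. Fallback: set out from bromophenol 17. Deprotonation with n-BuLi and bromine–lithium exchange with t-BuLi (THF, −78 °C) would give the lithium 2-lithiophenoxide F1, which is acylated with N-methoxy-N-methylacetamide to the 2-hydroxyacetophenone F2. Claisen–Schmidt condensation of F2 with aldehyde 22 (KOH, EtOH, rt) comes back to the route at chalcone 27. The acyl position is fixed by the bromine, so regiochemistry is no longer at stake.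

2. Step 16 (enantioselective oxa-Michael closure). Facial selection on an enone without a second activating group may be weak, and reversible ring opening under the basic catalyst may erode the C2 configuration. Fallback: set out from 27 and close ring C unselectively (NaOAc, EtOH, reflux) to 28 together with its C2 epimer F3. Because of the two side-chain centres these are diastereomers, to be separated by preparative HPLC (chiral stationary phase if needed). The unwanted epimer F3 is reopened to 27 by retro-oxa-Michael reaction (KOH, EtOH) and cycled again; the route is rejoined at 28.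

3. Step 10 (Negishi coupling). Zinc insertion into the β-branched iodide may be sluggish, oxidative addition at the doubly ortho-substituted C–I bond may be slow enough for β-hydride elimination of the alkylpalladium to compete, and discrimination between iodide and bromide may be lost. Fallback: B-alkyl Suzuki–Miyaura coupling, setting out from iodide 9. Iodine–lithium exchange (t-BuLi, Et2O, −78 °C) would give the primary alkyllithium F4, and capture with B-methoxy-9-borabicyclo[3.3.1]nonane the lithium alkyl(methoxy)borate F5. F5 is coupled with 14 (PdCl2(dppf), K3PO4, DMF/H2O, rt), coming back to the route at 16; any acetate hydrolysed by the aqueous base converges in step 11.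

**Further compounds**

F1 | step 15 | lithium 2-lithio-3,5-bis(methoxymethoxy)-6-[(2R,3S)-4-(methoxymethoxy)-3-methyl-2-(prop-2-en-1-yl)butyl]phenoxide | C=CC[C@H](Cc1c(OCOC)cc(OCOC)c([Li])c1[O-])[C@H](C)COCOC.[Li+]
F2 | step 15 | 1-{2-hydroxy-4,6-bis(methoxymethoxy)-3-[(2R,3S)-4-(methoxymethoxy)-3-methyl-2-(prop-2-en-1-yl)butyl]phenyl}ethan-1-one | C=CC[C@H](Cc1c(OCOC)cc(OCOC)c(C(C)=O)c1O)[C@H](C)COCOC
F3 | step 16 | (2R)-2-[2,4-bis(methoxymethoxy)phenyl]-5,7-bis(methoxymethoxy)-8-[(2R,3S)-4-(methoxymethoxy)-3-methyl-2-(prop-2-en-1-yl)butyl]chroman-4-one (C2 epimer of 28) | C=CC[C@H](Cc1c(OCOC)cc(OCOC)c2c1O[C@@H](c1ccc(OCOC)cc1OCOC)CC2=O)[C@H](C)COCOC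
F4 | step 10 | primary alkyllithium from 9, [4-(methoxymethoxy)-3-methyl-2-(prop-2-en-1-yl)butyl]lithium | C=CC[C@H](C[Li])[C@H](C)COCOC
F5 | step 10 | lithium B-methoxy-B-[4-(methoxymethoxy)-3-methyl-2-(prop-2-en-1-yl)butyl]-9-borabicyclo[3.3.1]nonan-9-uide | C=CC[C@H](C[B-]1(OC)C2CCCC1CCC2)[C@H](C)COCOC.[Li+]
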